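**Plan**
Retrosynthesis: the five benzyl ethers and the C2 acetal oxygen go first; the isoflavan pyran ring is then cut at C3–C4 and O1–C2, the diaryl carbinol at its bond to C6 of the flavanone, and the enol ether at its aryl–vinyl bond.
Enabling feature: O1 and C4 are ortho substituents of ring A, so O1–C8a–C4a–C4 is a masked ortho-quinone methide and C2–C3 a masked enol ether. The pyran ring (O1, C2, C3, C4, C4a, C8a) is the only ring that has to be built.
Forward: (2S)-naringenin is benzylated, iodinated at C6 and joined to a ring A salicylaldehyde (Nozaki–Hiyama–Kishi). Ring B is turned into an (E)-β-aryl enol ether from 2,6-dimethoxyphenol. A chiral phosphoric acid then closes the pyran ring by an oxa-[4+2] addition.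
Finish: the C2 acetal is reduced to CH2 and the benzyl groups are removed by hydrogenolysis.
Stereochemistry: the flavanone (2S) centre comes from naringenin and meets no enolising base once O5 is alkylated. C4 (S) is set by the catalyst-controlled face of the methide, and C3 (R) by the endo-alkoxy transition state of the (E)-alkene (3,4-trans).

Key step: step 11

Assumption: one enantiomer of TRIP, 3,3'-bis(2,4,6-triisopropylphenyl)-1,1'-binaphthyl-2,2'-diyl hydrogen phosphate, is taken to open the methide face that leads to (3R,4S); that enantiomer is chosen by a test run.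

**Route**

Step 1
Reactants: 1 (2S)-naringenin
Product: 2 (2S)-7-(benzyloxy)-2-[4-(benzyloxy)phenyl]-5-hydroxychroman-4-one
Conditions: BnOH (2.2 equiv), PPh3, DIAD, THF, 0 °C to rt
Reagents that add atoms: benzyl alcohol OCc1ccccc1
Why: A Mitsunobu etherification should alkylate the two acidic, unchelated phenols (O7 and O4') and leave the hydrogen-bonded 5-OH, and because no phenoxide is held in solution the base-triggered opening of the pyranone that would racemise C2 is avoided.

Step 2
Reactants: 2 (2S)-7-(benzyloxy)-2-[4-(benzyloxy)phenyl]-5-hydroxychroman-4-one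
Product: 3 (2S)-7-(benzyloxy)-2-[4-(benzyloxy)phenyl]-5-hydroxy-6-iodochroman-4-one
Conditions: BnMe3N+ ICl2− (1.05 equiv), CaCO3, CH2Cl2–MeOH, rt
Reagents that add atoms: benzyltrimethylammonium dichloroiodate C[N+](C)(C)Cc1ccccc1.Cl[I-]Cl
Why: Electrophilic aromatic iodination of 5-hydroxy-7-alkoxy flavonoids with this reagent is directed ortho to the free chelated phenol, so iodine should enter at C6 and not at C8, while CaCO3 takes up the HCl.

Step 3
Reactants: 3 (2S)-7-(benzyloxy)-2-[4-(benzyloxy)phenyl]-5-hydroxy-6-iodochroman-4-one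
Product: 4 (2S)-5,7-bis(benzyloxy)-2-[4-(benzyloxy)phenyl]-6-iodochroman-4-one
Conditions: BnBr, Ag2O, 4 Å MS, CH2Cl2, dark, rt to 40 °C
Reagents that add atoms: benzyl bromide BrCc1ccccc1
Why: Silver oxide mediated O-alkylation (a Williamson etherification without a soluble base) should benzylate the chelated phenol without forming the C3 enolate, whose β-elimination of the ring oxygen would open the flavanone and scramble C2.

Step 4
Reactants: 5 2,4-dihydroxybenzaldehyde
Product: 6 4-(benzyloxy)-2-hydroxybenzaldehyde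
Conditions: BnBr (1.05 equiv), NaHCO3, KI (cat.), MeCN, 80 °C
Reagents that add atoms: benzyl bromide BrCc1ccccc1
Why: In this Williamson etherification the weak base deprotonates only the more acidic 4-OH, the 2-OH being tied to the aldehyde by a hydrogen bond, so mono-benzylation at O4 is expected.

Step 5
Reactants: 6 4-(benzyloxy)-2-hydroxybenzaldehyde
Product: 7 4-(benzyloxy)-2-[(tert-butyldimethylsilyl)oxy]benzaldehyde
Conditions: TBSCl, imidazole, CH2Cl2, rt
Reagents that add atoms: tert-butyldimethylsilyl chloride CC(C)(C)[Si](C)(C)Cl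
Why: Imidazole-promoted silylation turns the acidic phenol, which would protonate an aryl–chromium bond, into a silyl ether that fluoride later removes under near-neutral conditions.

Step 6
Reactants: 4 (2S)-5,7-bis(benzyloxy)-2-[4-(benzyloxy)phenyl]-6-iodochroman-4-one; 7 4-(benzyloxy)-2-[(tert-butyldimethylsilyl)oxy]benzaldehyde
Product: 8 (2S)-5,7-bis(benzyloxy)-2-[4-(benzyloxy)phenyl]-6-[{4-(benzyloxy)-2-[(tert-butyldimethylsilyl)oxy]phenyl}(hydroxy)methyl]chroman-4-one (both carbinol epimers)
Conditions: CrCl2 (4 equiv), NiCl2 (2 mol%), degassed DMF, rt; aq. NH4Cl work-up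
Reagents that add atoms: none
Why: In the Nozaki–Hiyama–Kishi reaction zerovalent nickel inserts into the aryl–iodine bond and passes the aryl group to chromium, giving a non-basic nucleophile that should add to the aldehyde and ignore the enolisable flavanone ketone; the new carbinol centre is not controlled, which does not matter because both epimers lead to the same quinone methide.

Step 7
Reactants: 8 (2S)-5,7-bis(benzyloxy)-2-[4-(benzyloxy)phenyl]-6-[{4-(benzyloxy)-2-[(tert-butyldimethylsilyl)oxy]phenyl}(hydroxy)methyl]chroman-4-one (both carbinol epimers)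
Product: 9 (2S)-5,7-bis(benzyloxy)-2-[4-(benzyloxy)phenyl]-6-{[4-(benzyloxy)-2-hydroxyphenyl](hydroxy)methyl}chroman-4-one (both carbinol epimers)
Conditions: TBAF, AcOH (1:1), THF, 0 °C
Reagents that add atoms: none
Why: Fluoride cleaves the aryl silyl ether (desilylation), the acetic acid buffer keeping the medium mild enough that the flavanone does not open and the doubly benzylic alcohol does not ionise, and a silyl group that may have moved to the carbinol oxygen is removed as well.

Step 8
Reactants: 10 2,6-dimethoxyphenol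
Product: 11 2-(benzyloxy)-1,3-dimethoxybenzene
Conditions: BnBr, K2CO3, DMF, rt
Reagents that add atoms: benzyl bromide BrCc1ccccc1
Why: A plain Williamson etherification protects the phenol and, by making it the twisted central alkoxy group of a 1,2,3-trialkoxybenzene, prepares the ring for substitution next to an outer methoxy group.

Step 9
Reactants: 11 2-(benzyloxy)-1,3-dimethoxybenzene
Product: 12 2-(benzyloxy)-4-bromo-1,3-dimethoxybenzene
Conditions: NBS (1.0 equiv), MeCN, 0 °C to rt
Reagents that add atoms: N-bromosuccinimide O=C1CCC(=O)N1Br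
Why: Electrophilic aromatic bromination of 1,2,3-trialkoxybenzenes goes para to an outer methoxy group because the central, out-of-plane alkoxy group donates little, so bromine should enter at C4.

Step 10
Reactants: 12 2-(benzyloxy)-4-bromo-1,3-dimethoxybenzene; 13 (E)-2-(2-ethoxyvinyl)-4,4,5,5-tetramethyl-1,3,2-dioxaborolane
Product: 14 (E)-2-(benzyloxy)-4-(2-ethoxyvinyl)-1,3-dimethoxybenzene
Conditions: Pd(PPh3)4 (5 mol%), K2CO3, 1,4-dioxane–H2O, 85 °C
Reagents that add atoms: none
Why: The Suzuki–Miyaura coupling transfers the alkenyl group with retention of the double-bond geometry, so the (E)-boronate should give the (E)-enol ether, which is stable to the aqueous base.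

Step 11
Reactants: 9 (2S)-5,7-bis(benzyloxy)-2-[4-(benzyloxy)phenyl]-6-{[4-(benzyloxy)-2-hydroxyphenyl](hydroxy)methyl}chroman-4-one (both carbinol epimers); 14 (E)-2-(benzyloxy)-4-(2-ethoxyvinyl)-1,3-dimethoxybenzene
Product: 16 (2S)-5,7-bis(benzyloxy)-2-[4-(benzyloxy)phenyl]-6-{(2S,3R,4S)-7-(benzyloxy)-3-[3-(benzyloxy)-2,4-dimethoxyphenyl]-2-ethoxychroman-4-yl}chroman-4-one, via ring A ortho-quinone methide 15 (not isolated)
Conditions: 14 (1.5 equiv), TRIP (10 mol%, the enantiomer that gives 3R,4S), 5 Å MS, toluene, 0 °C to rt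
Reagents that add atoms: none
Why: The acid should dehydrate carbinol 9 to the (E)-ortho-quinone methide 15 of ring A and stay hydrogen-bonded to its carbonyl oxygen; the β-carbon of enol ether 14 then attacks the methide carbon (C3–C4) and the ring A oxygen captures the oxocarbenium carbon (O1–C2). The closest known reaction type is the chiral phosphoric acid catalysed inverse-electron-demand oxa-Diels–Alder reaction of ortho-quinone methides, made in situ from 2-hydroxybenzhydrols, with enol ethers, enamides and styrenes. The pyran ring (O1, C2, C3, C4, C4a, C8a) closes in an asynchronous [4+2] mode, which in its stepwise limit is a 6-exo-trig attack of O1 on the oxocarbenium ion. C4 is set by the methide face that the bound chiral phosphate leaves open, C3 by the transition state with the ethoxy group endo and the aryl group exo on the (E)-alkene, which puts the two aryl groups trans, and C2 by suprafacial addition to the (E)-alkene (2,3-trans) before it is erased in step 12. The step needs a single quinone methide, secured because only ring A has a free ortho hydroxyl while O5 and O7 of the flavanone are benzylated, 3,4-trans selectivity, secured by the defined (E) geometry of 14, and face selectivity far from the (2S) centre, which the catalyst must supply. Because the (2S) centre is present, a product from the wrong face would be a diastereomer and could be removed by chromatography.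

Step 12
Reactants: 16 (2S)-5,7-bis(benzyloxy)-2-[4-(benzyloxy)phenyl]-6-{(2S,3R,4S)-7-(benzyloxy)-3-[3-(benzyloxy)-2,4-dimethoxyphenyl]-2-ethoxychroman-4-yl}chroman-4-one
Product: 17 (2S)-5,7-bis(benzyloxy)-2-[4-(benzyloxy)phenyl]-6-{(3R,4S)-7-(benzyloxy)-3-[3-(benzyloxy)-2,4-dimethoxyphenyl]chroman-4-yl}chroman-4-one
Conditions: Et3SiH (4 equiv), BF3·OEt2 (2 equiv), CH2Cl2, −78 to −40 °C
Reagents that add atoms: none
Why: In this ionic hydrogenation BF3·OEt2 ionises the cyclic acetal to the ring oxocarbenium ion and the silane delivers hydride to C2, which becomes a methylene, while C3 and C4 are not involved and the ketone and benzyl ethers are spared at low temperature.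

Step 13
Reactants: 17 (2S)-5,7-bis(benzyloxy)-2-[4-(benzyloxy)phenyl]-6-{(3R,4S)-7-(benzyloxy)-3-[3-(benzyloxy)-2,4-dimethoxyphenyl]chroman-4-yl}chroman-4-one
Product: 18 (2S)-5,7-dihydroxy-6-[(3R,4S)-7-hydroxy-3-(3-hydroxy-2,4-dimethoxyphenyl)chroman-4-yl]-2-(4-hydroxyphenyl)chroman-4-one
Conditions: H2 (1 atm), 10% Pd/C, EtOAc–MeOH, rt
Reagents that add atoms: none
Why: Catalytic hydrogenolysis cleaves the five benzyl aryl ethers under neutral conditions, and at room temperature with the reaction stopped when uptake ends the methyl ethers, the ketone, the benzylic ring oxygen of the flavanone and the three stereocentres should stay untouched.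

**Compound list**
1 | (2S)-naringenin | O=C1C[C@@H](c2ccc(O)cc2)Oc2cc(O)cc(O)c12 | starting material
2 | (2S)-7-(benzyloxy)-2-[4-(benzyloxy)phenyl]-5-hydroxychroman-4-one | O=C1C[C@@H](c2ccc(OCc3ccccc3)cc2)Oc2cc(OCc3ccccc3)cc(O)c12 | intermediate
3 | (2S)-7-(benzyloxy)-2-[4-(benzyloxy)phenyl]-5-hydroxy-6-iodochroman-4-one | O=C1C[C@@H](c2ccc(OCc3ccccc3)cc2)Oc2cc(OCc3ccccc3)c(I)c(O)c12 | intermediate
4 | (2S)-5,7-bis(benzyloxy)-2-[4-(benzyloxy)phenyl]-6-iodochroman-4-one | O=C1C[C@@H](c2ccc(OCc3ccccc3)cc2)Oc2cc(OCc3ccccc3)c(I)c(OCc3ccccc3)c12 | intermediate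
5 | 2,4-dihydroxybenzaldehyde | O=Cc1ccc(O)cc1O | starting material
6 | 4-(benzyloxy)-2-hydroxybenzaldehyde | O=Cc1ccc(OCc2ccccc2)cc1O | intermediate
7 | 4-(benzyloxy)-2-[(tert-butyldimethylsilyl)oxy]benzaldehyde | O=Cc1ccc(OCc2ccccc2)cc1O[Si](C)(C)C(C)(C)C | intermediate
8 | (2S)-5,7-bis(benzyloxy)-2-[4-(benzyloxy)phenyl]-6-[{4-(benzyloxy)-2-[(tert-butyldimethylsilyl)oxy]phenyl}(hydroxy)methyl]chroman-4-one, carbinol centre as both epimers | OC(c1ccc(OCc2ccccc2)cc1O[Si](C)(C)C(C)(C)C)c1c(OCc2ccccc2)cc2c(c1OCc1ccccc1)C(=O)C[C@@H](c1ccc(OCc3ccccc3)cc1)O2 | intermediate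
9 | (2S)-5,7-bis(benzyloxy)-2-[4-(benzyloxy)phenyl]-6-{[4-(benzyloxy)-2-hydroxyphenyl](hydroxy)methyl}chroman-4-one, carbinol centre as both epimers | OC(c1ccc(OCc2ccccc2)cc1O)c1c(OCc2ccccc2)cc2c(c1OCc1ccccc1)C(=O)C[C@@H](c1ccc(OCc3ccccc3)cc1)O2 | intermediate
10 | 2,6-dimethoxyphenol | COc1cccc(OC)c1O | starting material
11 | 2-(benzyloxy)-1,3-dimethoxybenzene | COc1cccc(OC)c1OCc1ccccc1 | intermediate
12 | 2-(benzyloxy)-4-bromo-1,3-dimethoxybenzene | COc1ccc(Br)c(OC)c1OCc1ccccc1 | intermediate
13 | (E)-2-(2-ethoxyvinyl)-4,4,5,5-tetramethyl-1,3,2-dioxaborolane | CCO/C=C/B1OC(C)(C)C(C)(C)O1 | starting material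
14 | (E)-2-(benzyloxy)-4-(2-ethoxyvinyl)-1,3-dimethoxybenzene | CCO/C=C/c1ccc(OC)c(OCc2ccccc2)c1OC | intermediate
15 | ring A ortho-quinone methide, (2S)-5,7-bis(benzyloxy)-2-[4-(benzyloxy)phenyl]-6-{(E)-[4-(benzyloxy)-6-oxocyclohexa-2,4-dien-1-ylidene]methyl}chroman-4-one | O=C1C=C(OCc2ccccc2)C=C/C1=C\c1c(OCc2ccccc2)cc2c(c1OCc1ccccc1)C(=O)C[C@@H](c1ccc(OCc3ccccc3)cc1)O2 | intermediate
16 | (2S)-5,7-bis(benzyloxy)-2-[4-(benzyloxy)phenyl]-6-{(2S,3R,4S)-7-(benzyloxy)-3-[3-(benzyloxy)-2,4-dimethoxyphenyl]-2-ethoxychroman-4-yl}chroman-4-one | COc1ccc([C@@H]2[C@@H](OCC)Oc3cc(OCc4ccccc4)ccc3[C@H]2c2c(OCc3ccccc3)cc3c(c2OCc2ccccc2)C(=O)C[C@@H](c2ccc(OCc4ccccc4)cc2)O3)c(OC)c1OCc1ccccc1 | intermediate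
17 | (2S)-5,7-bis(benzyloxy)-2-[4-(benzyloxy)phenyl]-6-{(3R,4S)-7-(benzyloxy)-3-[3-(benzyloxy)-2,4-dimethoxyphenyl]chroman-4-yl}chroman-4-one | COc1ccc([C@@H]2COc3cc(OCc4ccccc4)ccc3[C@H]2c2c(OCc3ccccc3)cc3c(c2OCc2ccccc2)C(=O)C[C@@H](c2ccc(OCc4ccccc4)cc2)O3)c(OC)c1OCc1ccccc1 | intermediate
18 | (2S)-5,7-dihydroxy-6-[(3R,4S)-7-hydroxy-3-(3-hydroxy-2,4-dimethoxyphenyl)chroman-4-yl]-2-(4-hydroxyphenyl)chroman-4-one | COc1ccc([C@@H]2COc3cc(O)ccc3[C@H]2c2c(O)cc3c(c2O)C(=O)C[C@@H](c2ccc(O)cc2)O3)c(OC)c1O | target

**Totals**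
Total step count: 13.
Longest linear sequence: 8 steps (steps 1, 2, 3, 6, 7, 11, 12, 13, from naringenin).

**Steps most likely to fail**

Step 11. The methide carbon is flanked by the two benzyloxy groups of the flavanone ring. Addition may be slow, so that traces of water hydrolyse the enol ether, or the phosphate may discriminate the two methide faces poorly. The fallback sets out from 9 and 14 and comes back at 17; it makes the nucleophile, not the electrophile, the chiral partner. Enol ether 14 is hydrolysed (aq. HCl, THF) to (3-benzyloxy-2,4-dimethoxyphenyl)acetaldehyde F1. F1 and carbinol 9 are combined with 2-[diphenyl(trimethylsilyloxy)methyl]pyrrolidine (antipode chosen on a test scale) and benzoic acid in toluene. The enamine of F1 should add to methide 15 and the phenol should close onto the released aldehyde. This enamine-catalysed Michael addition–hemiacetalisation, a known way to 3,4-trans chroman-2-ols, forms the same C3–C4 and O1–C2 bonds and should give the chroman-2-ol (lactol) F2. The conditions of step 12 then reduce F2 to 17.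

Step 6. Oxidative addition and transfer to chromium at an aryl iodide with two ortho benzyloxy groups may be slow, and protodeiodination or pinacol coupling of 7 may take over. The fallback sets out from 4 and comes back at 9; it reverses the polarity of the coupling. Iodide 4 is formylated by palladium-catalysed reductive carbonylation (Pd(PPh3)4, CO, Bu3SnH, THF, 50 °C) to (2S)-5,7-bis(benzyloxy)-2-[4-(benzyloxy)phenyl]-4-oxochroman-6-carbaldehyde F3. Commercial 3-(benzyloxy)phenol is converted with EtMgBr into bromomagnesium 3-(benzyloxy)phenoxide F4. F4 should add to F3 in toluene at rt through its carbon ortho to oxygen and para to the benzyloxy group (ortho-selective hydroxyalkylation of a magnesium phenoxide). This should give carbinol 9 directly, and steps 4, 5 and 7 are no longer needed.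

Step 3. The phenol is chelated to the ketone and flanked by iodine, so O-alkylation may stall. Forcing it with a stronger base would enolise C3, open the pyranone and erode the (2S) centre. The fallback sets out from 3 and comes back at 4; it takes the carbonyl out of play during the alkylation. NaBH4 (MeOH–THF, 0 °C) reduces 3 to (2S)-7-(benzyloxy)-2-[4-(benzyloxy)phenyl]-6-iodochromane-4,5-diol F5. With no enolisable ketone left, BnBr and K2CO3 in DMF at rt should benzylate the now ordinary phenol (the secondary alcohol is not alkylated by carbonate) to (2S)-5,7-bis(benzyloxy)-2-[4-(benzyloxy)phenyl]-6-iodochroman-4-ol F6. Dess–Martin periodinane (NaHCO3, CH2Cl2, rt) re-oxidises the benzylic alcohol to the ketone and returns 4.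

Further compounds
F1 | step 11 | (3-benzyloxy-2,4-dimethoxyphenyl)acetaldehyde | O=CCc1ccc(OC)c(OCc2ccccc2)c1OC
F2 | step 11 | (2S)-5,7-bis(benzyloxy)-2-[4-(benzyloxy)phenyl]-6-{(3R,4S)-7-(benzyloxy)-3-[3-(benzyloxy)-2,4-dimethoxyphenyl]-2-hydroxychroman-4-yl}chroman-4-one (both anomers) | COc1ccc([C@@H]2C(O)Oc3cc(OCc4ccccc4)ccc3[C@H]2c2c(OCc3ccccc3)cc3c(c2OCc2ccccc2)C(=O)C[C@@H](c2ccc(OCc4ccccc4)cc2)O3)c(OC)c1OCc1ccccc1
F3 | step 6 | (2S)-5,7-bis(benzyloxy)-2-[4-(benzyloxy)phenyl]-4-oxochroman-6-carbaldehyde | O=Cc1c(OCc2ccccc2)cc2c(c1OCc1ccccc1)C(=O)C[C@@H](c1ccc(OCc3ccccc3)cc1)O2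
F4 | step 6 | bromomagnesium 3-(benzyloxy)phenoxide | [O-]c1cccc(OCc2ccccc2)c1.[Mg+2].[Br-]
F5 | step 3 | (2S)-7-(benzyloxy)-2-[4-(benzyloxy)phenyl]-6-iodochromane-4,5-diol (both 4-epimers) | OC1C[C@@H](c2ccc(OCc3ccccc3)cc2)Oc2cc(OCc3ccccc3)c(I)c(O)c12
F6 | step 3 | (2S)-5,7-bis(benzyloxy)-2-[4-(benzyloxy)phenyl]-6-iodochroman-4-ol (both 4-epimers) | OC1C[C@@H](c2ccc(OCc3ccccc3)cc2)Oc2cc(OCc3ccccc3)c(I)c(OCc3ccccc3)c12
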